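**Plan**

- Retrosynthesis: both pyranones are opened first, the ring A lactone at C3–C4 and O1–C2 and the ring B lactone at C4'–C4a' and O1'–C2'. This leaves a tetra-ortho-substituted biaryl made of a salicylate (ring A) and an orcinol ether (ring B).
- Enabling feature: ring A (C4a, C5, C6, C7, C8, C8a) is a pentasubstituted resorcinol whose only C–H, C8, lies between the oxygen-bearing C7 and C8a. A vinylketene and a terminal alkoxyacetylene deliver exactly this pattern, so ring A is cut at C8–C8a, C6–C7 and C4a–C8a.
- Axis carbon C6 is traced back to a diazo carbon that already carries ring B. The C6–C8' bond is therefore made early as a plain aryl–CH2 bond and never by aryl–aryl coupling.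
- Forward order: ring B (purchased) → benzylic zinc addition to a C5 enal, oxidation, diazo transfer → ring A by the Wolff/[2+2]/4π/6π cascade with methoxyacetylene → ring A pyranone by acetate Claisen closure → debenzylation → ring B pyranone by malonate annulation → last O-methylation.
- Stereochemistry: the target has no stereocentre. The purchased E-alkene places the ester outside at the closing terminus, and the axis forms as a racemate.

Key step: step 8

Assumption: the target SMILES carries no descriptor for the C6–C8' axis, so the racemate is taken as the goal; unprimed locants refer to the coumarin built on ring A, primed locants to the coumarin built on ring B.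

**Step 1**
Reactants: 1 3-methoxy-5-methylphenol (orcinol monomethyl ether)
Product: 2 1-(benzyloxy)-3-methoxy-5-methylbenzene
Conditions: BnBr, K2CO3, acetone, reflux
Reagents that add atoms: benzyl bromide, BrCc1ccccc1
Why: Williamson etherification of the only free phenol masks the oxygen that will become O1' with a group that can later be removed under neutral conditions.

**Step 2**
Reactants: 2 1-(benzyloxy)-3-methoxy-5-methylbenzene
Product: 4 [2-(benzyloxy)-6-methoxy-4-methylphenyl]methanol, via aryllithium 3 (not isolated)
Conditions: n-BuLi, THF, 0 °C; (CH2O)n, 0 °C → rt; H2O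
Reagents that add atoms: paraformaldehyde (reacts as formaldehyde), C=O
Why: Directed ortho-metalation takes place at the ring position flanked by both alkoxy groups, which should be lithiated by n-BuLi well before the OCH2Ph protons, and the aryllithium adds to formaldehyde to form the future C6–C8' bond and the benzylic alcohol in one operation.

**Step 3**
Reactants: 4 [2-(benzyloxy)-6-methoxy-4-methylphenyl]methanol
Product: 5 1-(benzyloxy)-2-(chloromethyl)-3-methoxy-5-methylbenzene
Conditions: MsCl, Et3N, CH2Cl2, −10 → 0 °C; used at once
Reagents that add atoms: methanesulfonyl chloride, CS(=O)(=O)Cl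
Why: Sulfonylation followed by in situ chloride displacement at this very electron-rich benzylic carbon gives the chloride in a basic medium, which limits Friedel–Crafts self-condensation.

**Step 4**
Reactants: 5 1-(benzyloxy)-2-(chloromethyl)-3-methoxy-5-methylbenzene; 6 ethyl (E)-3-methyl-4-oxobut-2-enoate
Product: 8 ethyl (E)-5-[2-(benzyloxy)-6-methoxy-4-methylphenyl]-4-hydroxy-3-methylpent-2-enoate (racemic), via benzylic zinc chloride 7 (not isolated)
Conditions: Zn dust, LiCl, THF, 0 → 25 °C; then 6, 0 → 25 °C; aq NH4Cl
Reagents that add atoms: none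
Why: LiCl-promoted zinc insertion into a benzylic chloride gives a soft organozinc that tolerates the ester and adds 1,2 to the aldehyde, the most electrophilic site of 6 (Grignard-type carbonyl addition), and the carbinol centre forms as a racemate that is erased in step 5.

**Step 5**
Reactants: 8 ethyl (E)-5-[2-(benzyloxy)-6-methoxy-4-methylphenyl]-4-hydroxy-3-methylpent-2-enoate
Product: 9 ethyl (E)-5-[2-(benzyloxy)-6-methoxy-4-methylphenyl]-3-methyl-4-oxopent-2-enoate
Conditions: Dess–Martin periodinane, CH2Cl2, 0 °C → rt
Reagents that add atoms: none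
Why: Dess–Martin oxidation of a secondary allylic alcohol is fast and nearly neutral, so the E-alkene and the acidic benzylic CH2 of the product should not be disturbed.

**Step 6**
Reactants: 9 ethyl (E)-5-[2-(benzyloxy)-6-methoxy-4-methylphenyl]-3-methyl-4-oxopent-2-enoate
Product: 10 ethyl (E)-5-[2-(benzyloxy)-6-methoxy-4-methylphenyl]-5-diazo-3-methyl-4-oxopent-2-enoate
Conditions: 4-acetamidobenzenesulfonyl azide, DBU, MeCN, 0 °C, dark
Reagents that add atoms: 4-acetamidobenzenesulfonyl azide, CC(=O)Nc1ccc(cc1)S(=O)(=O)N=[N+]=[N-]
Why: In this Regitz diazo transfer the benzylic CH2 is the only enolisable position of the ketone, its enolate attacks the terminal azide nitrogen, and the triazene collapses to the diazo ketone and the sulfonamide, as is known for benzyl ketones.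

**Step 7**
Reactants: 11 2-chloro-1,1-dimethoxyethane (chloroacetaldehyde dimethyl acetal)
Product: 13 methoxyacetylene, via sodium methoxyacetylide 12 (not isolated)
Conditions: NaNH2 (3.3 equiv), liquid NH3, −33 °C; cold aq NaCl; distilled into cold toluene
Reagents that add atoms: none
Why: Two amide-induced β-eliminations (methanol, then HCl) from the chloroacetal, the classical route to alkoxyacetylenes, give the acetylide that is protonated on quench, and the methyl ynol ether cannot fragment by retro-ene loss of an alkene and brings the O7 methyl group with it.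

**Step 8**
Reactants: 10 ethyl (E)-5-[2-(benzyloxy)-6-methoxy-4-methylphenyl]-5-diazo-3-methyl-4-oxopent-2-enoate; 13 methoxyacetylene
Product: 18 ethyl 3-[2-(benzyloxy)-6-methoxy-4-methylphenyl]-6-hydroxy-4-methoxy-2-methylbenzoate, via aryl(vinyl)ketene 14 (not isolated), via vinylcyclobutenone 15 (not isolated), via dienylketene 16 (not isolated), via cyclohexadienone 17 (not isolated)
Conditions: 13 (5 equiv), toluene, 450 nm LED, 5 °C, sealed tube; then 90 °C
Reagents that add atoms: none
Why: Proposed new method: blue light excites the visible band that the aryl group lends to the diazo ketone, N2 leaves and the alkenyl group shifts from the carbonyl carbon to the former diazo carbon (Wolff rearrangement, C5–C6), so that aryl(vinyl)ketene 14 carries ring B on C6 before ring A exists. The CH terminus of 13, the nucleophilic end of the ynol ether, attacks the electrophilic ketene carbon (C8–C8a) and the oxygen-bearing carbon bonds to C6 (C6–C7) in a [2+2] cycloaddition to 15; heating opens 15 by four-electron conrotation (the old C6–C8a bond breaks) to 16, which closes ring A by six-electron disrotatory electrocyclisation between C8a and C4a, and 17 enolises to the phenol. The closest known reaction type is the Danheiser benzannulation in its photochemical Wolff variant with alkoxy- and silyloxyalkynes, and the visible-light Wolff rearrangement of α-aryl-α-diazo ketones is known on its own; new is their combination on a diazo carbon that bears a di-ortho-substituted aryl group. The regiochemistry (OMe on C7 beside the axis, H on C8) follows from the matched polarity of ketene and ynol ether and needs no further control element. The closure is kept chemoselective by the substrate: both ortho positions of ring B are blocked, so closure onto the aryl ring to a naphthol is impossible, the ring opening of 15 is reversible so that material funnels through the isomer of 16 with alkenyl and ketenyl groups cis, and the E-alkene puts H inside and the ester outside at the closing terminus. No stereocentre survives (the quaternary carbon of 15 and the C4a–H centre of 17 are lost); the C6–C8' axis becomes stereogenic here and forms as a racemate, which is all the target requires.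

**Step 9**
Reactants: 18 ethyl 3-[2-(benzyloxy)-6-methoxy-4-methylphenyl]-6-hydroxy-4-methoxy-2-methylbenzoate
Product: 19 ethyl 6-acetoxy-3-[2-(benzyloxy)-6-methoxy-4-methylphenyl]-4-methoxy-2-methylbenzoate
Conditions: Ac2O, pyridine, DMAP (cat.), CH2Cl2, rt
Reagents that add atoms: acetic anhydride, CC(=O)OC(C)=O
Why: DMAP-catalysed O-acylation of the hydrogen-bonded salicylate phenol installs the two carbons that become C2 and C3.

**Step 10**
Reactants: 19 ethyl 6-acetoxy-3-[2-(benzyloxy)-6-methoxy-4-methylphenyl]-4-methoxy-2-methylbenzoate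
Product: 20 6-[2-(benzyloxy)-6-methoxy-4-methylphenyl]-4-hydroxy-7-methoxy-5-methyl-2H-chromen-2-one
Conditions: LiN(iPr)2 (3 equiv), THF, −78 °C → rt; 1 M HCl
Reagents that add atoms: none
Why: In this intramolecular Claisen (Dieckmann-type) condensation the acetate enolate attacks the neighbouring ester through a six-membered transition state, ethoxide leaves and the product is drained off as its stable enolate, which is the established way from O-acetylsalicylates to 4-hydroxycoumarins, 5-methyl-substituted ones included.

**Step 11**
Reactants: 20 6-[2-(benzyloxy)-6-methoxy-4-methylphenyl]-4-hydroxy-7-methoxy-5-methyl-2H-chromen-2-one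
Product: 21 6-[2-(benzyloxy)-6-methoxy-4-methylphenyl]-4,7-dimethoxy-5-methyl-2H-chromen-2-one
Conditions: Me2SO4, K2CO3, acetone, reflux
Reagents that add atoms: dimethyl sulfate, COS(=O)(=O)OC
Why: O-alkylation of the 4-hydroxycoumarin anion with a hard methylating agent gives the 4-methoxycoumarin and blocks this nucleophilic enol before the second annulation.

**Step 12**
Reactants: 21 6-[2-(benzyloxy)-6-methoxy-4-methylphenyl]-4,7-dimethoxy-5-methyl-2H-chromen-2-one
Product: 22 6-(2-hydroxy-6-methoxy-4-methylphenyl)-4,7-dimethoxy-5-methyl-2H-chromen-2-one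
Conditions: H2 (1 atm), Pd/C, EtOAc–MeOH, rt
Reagents that add atoms: none
Why: Catalytic hydrogenolysis cleaves the benzylic C–O bond under neutral conditions, while the trisubstituted, donor-substituted C3–C4 double bond of the 4-methoxycoumarin should be reduced much more slowly.

**Step 13**
Reactants: 22 6-(2-hydroxy-6-methoxy-4-methylphenyl)-4,7-dimethoxy-5-methyl-2H-chromen-2-one; 23 2,2-dimethyl-1,3-dioxane-4,6-dione (Meldrum's acid)
Product: 25 8-(4,7-dimethoxy-5-methyl-2-oxo-2H-chromen-6-yl)-4-hydroxy-7-methoxy-5-methyl-2H-chromen-2-one, via aryl hydrogen malonate 24 (not isolated)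
Conditions: 23 (1.2 equiv), toluene, 110 °C; evaporate; P2O5 in MeSO3H (Eaton's reagent), 65 °C; ice water
Reagents that add atoms: none
Why: The phenol opens Meldrum's acid to the aryl hydrogen malonate, whose acid group then undergoes intramolecular Friedel–Crafts acylation at C4a', the only free position ortho to the oxygen and also para to the O7' methoxy group, which closes the second six-membered pyranone by the known phenol-to-4-hydroxycoumarin annulation.

**Step 14**
Reactants: 25 8-(4,7-dimethoxy-5-methyl-2-oxo-2H-chromen-6-yl)-4-hydroxy-7-methoxy-5-methyl-2H-chromen-2-one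
Product: 26 4,4',7,7'-tetramethoxy-5,5'-dimethyl-6,8'-bi(2H-chromene)-2,2'-dione (CNP0271624.0, racemic)
Conditions: Me2SO4 (excess), K2CO3, acetone, reflux
Reagents that add atoms: dimethyl sulfate, COS(=O)(=O)OC
Why: This is the same O-methylation of a 4-hydroxycoumarin anion as in step 11, and the excess reagent would also make good any loss of the enol methyl group on the ring A pyranone during the acidic step 13.

**Compound list**

1 | 3-methoxy-5-methylphenol | COc1cc(C)cc(O)c1 | starting material
2 | 1-(benzyloxy)-3-methoxy-5-methylbenzene | COc1cc(C)cc(OCc2ccccc2)c1 | intermediate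
3 | [2-(benzyloxy)-6-methoxy-4-methylphenyl]lithium | [Li]c1c(OC)cc(C)cc1OCc1ccccc1 | intermediate
4 | [2-(benzyloxy)-6-methoxy-4-methylphenyl]methanol | OCc1c(OC)cc(C)cc1OCc1ccccc1 | intermediate
5 | 1-(benzyloxy)-2-(chloromethyl)-3-methoxy-5-methylbenzene | ClCc1c(OC)cc(C)cc1OCc1ccccc1 | intermediate
6 | ethyl (E)-3-methyl-4-oxobut-2-enoate | CCOC(=O)/C=C(\C)C=O | starting material
7 | [2-(benzyloxy)-6-methoxy-4-methylbenzyl]zinc chloride | Cl[Zn]Cc1c(OC)cc(C)cc1OCc1ccccc1 | intermediate
8 | ethyl (E)-5-[2-(benzyloxy)-6-methoxy-4-methylphenyl]-4-hydroxy-3-methylpent-2-enoate (racemic) | CCOC(=O)/C=C(\C)C(O)Cc1c(OC)cc(C)cc1OCc1ccccc1 | intermediate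
9 | ethyl (E)-5-[2-(benzyloxy)-6-methoxy-4-methylphenyl]-3-methyl-4-oxopent-2-enoate | CCOC(=O)/C=C(\C)C(=O)Cc1c(OC)cc(C)cc1OCc1ccccc1 | intermediate
10 | ethyl (E)-5-[2-(benzyloxy)-6-methoxy-4-methylphenyl]-5-diazo-3-methyl-4-oxopent-2-enoate | CCOC(=O)/C=C(\C)C(=O)C(=[N+]=[N-])c1c(OC)cc(C)cc1OCc1ccccc1 | intermediate
11 | 2-chloro-1,1-dimethoxyethane | COC(CCl)OC | starting material
12 | sodium methoxyacetylide | [Na+].[C-]#COC | intermediate
13 | methoxyacetylene | C#COC | intermediate
14 | ethyl (E)-4-[2-(benzyloxy)-6-methoxy-4-methylphenyl]-3-methyl-5-oxopenta-2,4-dienoate | CCOC(=O)/C=C(\C)C(=C=O)c1c(OC)cc(C)cc1OCc1ccccc1 | intermediate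
15 | ethyl (E)-3-{1-[2-(benzyloxy)-6-methoxy-4-methylphenyl]-2-methoxy-4-oxocyclobut-2-en-1-yl}but-2-enoate (racemic) | CCOC(=O)/C=C(\C)C1(C(=O)C=C1OC)c1c(OC)cc(C)cc1OCc1ccccc1 | intermediate
16 | ethyl (2E,4Z)-4-[2-(benzyloxy)-6-methoxy-4-methylphenyl]-5-methoxy-3-methyl-7-oxohepta-2,4,6-trienoate | CCOC(=O)/C=C(\C)/C(c1c(OC)cc(C)cc1OCc1ccccc1)=C(/OC)C=C=O | intermediate
17 | ethyl 3-[2-(benzyloxy)-6-methoxy-4-methylphenyl]-4-methoxy-2-methyl-6-oxocyclohexa-2,4-diene-1-carboxylate (racemic) | CCOC(=O)C1C(=O)C=C(OC)C(=C1C)c1c(OC)cc(C)cc1OCc1ccccc1 | intermediate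
18 | ethyl 3-[2-(benzyloxy)-6-methoxy-4-methylphenyl]-6-hydroxy-4-methoxy-2-methylbenzoate (racemic axis) | CCOC(=O)c1c(O)cc(OC)c(c1C)-c1c(OC)cc(C)cc1OCc1ccccc1 | intermediate
19 | ethyl 6-acetoxy-3-[2-(benzyloxy)-6-methoxy-4-methylphenyl]-4-methoxy-2-methylbenzoate | CCOC(=O)c1c(OC(C)=O)cc(OC)c(c1C)-c1c(OC)cc(C)cc1OCc1ccccc1 | intermediate
20 | 6-[2-(benzyloxy)-6-methoxy-4-methylphenyl]-4-hydroxy-7-methoxy-5-methyl-2H-chromen-2-one | COc1cc2oc(=O)cc(O)c2c(C)c1-c1c(OC)cc(C)cc1OCc1ccccc1 | intermediate
21 | 6-[2-(benzyloxy)-6-methoxy-4-methylphenyl]-4,7-dimethoxy-5-methyl-2H-chromen-2-one | COc1cc2oc(=O)cc(OC)c2c(C)c1-c1c(OC)cc(C)cc1OCc1ccccc1 | intermediate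
22 | 6-(2-hydroxy-6-methoxy-4-methylphenyl)-4,7-dimethoxy-5-methyl-2H-chromen-2-one | COc1cc2oc(=O)cc(OC)c2c(C)c1-c1c(OC)cc(C)cc1O | intermediate
23 | 2,2-dimethyl-1,3-dioxane-4,6-dione (Meldrum's acid) | CC1(C)OC(=O)CC(=O)O1 | starting material
24 | 3-[2-(4,7-dimethoxy-5-methyl-2-oxo-2H-chromen-6-yl)-3-methoxy-5-methylphenoxy]-3-oxopropanoic acid | COc1cc2oc(=O)cc(OC)c2c(C)c1-c1c(OC)cc(C)cc1OC(=O)CC(=O)O | intermediate
25 | 8-(4,7-dimethoxy-5-methyl-2-oxo-2H-chromen-6-yl)-4-hydroxy-7-methoxy-5-methyl-2H-chromen-2-one | COc1cc2oc(=O)cc(OC)c2c(C)c1-c1c(OC)cc(C)c2c(O)cc(=O)oc12 | intermediate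
26 | 4,4',7,7'-tetramethoxy-5,5'-dimethyl-6,8'-bi(2H-chromene)-2,2'-dione (racemic) | COc1cc2oc(=O)cc(OC)c2c(C)c1-c1c(OC)cc(C)c2c(OC)cc(=O)oc12 | target

Total step count: 14.
Longest linear sequence: 13 (steps 1–6 and 8–14; step 7 is a one-step side branch).

**Steps most likely to fail**

**Step 8.**
- Risk: the photogenerated acylcarbene may insert into the activated C–H bonds of the neighbouring benzyl ether before the alkenyl group has shifted. The [2+2] addition may also be too slow at a ketene shielded by the di-ortho-substituted ring B, so that ketene dimerisation or hydration takes over.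
- Fallback: this uses known chemistry, gives up ring construction and makes the axis by cross-coupling; it sets out from 2 and comes back at 18.
- Boron partner: aryllithium 3, generated as in step 2, is quenched with B(OMe)3 and hydrolysed to [2-(benzyloxy)-6-methoxy-4-methylphenyl]boronic acid F1.
- Bromide partner: commercial ethyl 2,4-dihydroxy-6-methylbenzoate is methylated at the non-chelated 4-OH (MeI, K2CO3, acetone) to ethyl 2-hydroxy-4-methoxy-6-methylbenzoate F2. NBS in MeCN at 0 °C then brominates para to the free phenol to give ethyl 3-bromo-6-hydroxy-4-methoxy-2-methylbenzoate F3.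
- Coupling: Suzuki–Miyaura reaction of F1 with F3 (Pd(OAc)2, SPhos, K3PO4, toluene–H2O, 100 °C), a ligand system established for tetra-ortho-substituted biaryls, should give 18.

**Step 6.**
- Risk: DBU or the sulfonamide anion may add in conjugate fashion to the doubly activated alkene. Base may scramble the alkene geometry. Azide capture may be slow at a hindered, only weakly acidic benzylic position.
- Fallback: this sets out from 9, comes back at 10 and replaces direct transfer by transfer to an activated 1,3-dicarbonyl compound under a weak base (detrifluoroacetylative diazo transfer).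
- Sequence: the kinetic lithium enolate of 9 (LiN(SiMe3)2, THF, −78 °C) is acylated with 2,2,2-trifluoroethyl trifluoroacetate to ethyl (E)-5-[2-(benzyloxy)-6-methoxy-4-methylphenyl]-7,7,7-trifluoro-3-methyl-4,6-dioxohept-2-enoate F4. Without purification F4 is treated with methanesulfonyl azide, Et3N and one equivalent of water in MeCN at rt. The trifluoroacetyl group leaves with the sulfonamide nitrogen and 10 results.

**Step 13.**
- Risk: acylation of a phenol that sits next to the axis may be sluggish. The malonate half-ester may decarboxylate before ring closure. The strongly acidic medium may erode the enol ether of the ring A pyranone.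
- Fallback: this sets out from 22, comes back at 25 and builds the pyranone stepwise from an acetophenone.
- Sequence: Ac2O and BF3·OEt2 at 85 °C (O-acetylation and Fries-type migration to the only free ortho position) should give 6-(3-acetyl-2-hydroxy-6-methoxy-4-methylphenyl)-4,7-dimethoxy-5-methyl-2H-chromen-2-one F5. NaH and dimethyl carbonate in toluene at reflux then carbonylate the methyl ketone enolate and close the lactone to 25. Dimethyl carbonate rather than the diethyl ester makes any alkoxide exchange at C4 degenerate.

**Further compounds**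

F1 | step 8 | [2-(benzyloxy)-6-methoxy-4-methylphenyl]boronic acid | OB(O)c1c(OC)cc(C)cc1OCc1ccccc1
F2 | step 8 | ethyl 2-hydroxy-4-methoxy-6-methylbenzoate | CCOC(=O)c1c(C)cc(OC)cc1O
F3 | step 8 | ethyl 3-bromo-6-hydroxy-4-methoxy-2-methylbenzoate | CCOC(=O)c1c(O)cc(OC)c(Br)c1C
F4 | step 6 | ethyl (E)-5-[2-(benzyloxy)-6-methoxy-4-methylphenyl]-7,7,7-trifluoro-3-methyl-4,6-dioxohept-2-enoate | CCOC(=O)/C=C(\C)C(=O)C(C(=O)C(F)(F)F)c1c(OC)cc(C)cc1OCc1ccccc1
F5 | step 13 | 6-(3-acetyl-2-hydroxy-6-methoxy-4-methylphenyl)-4,7-dimethoxy-5-methyl-2H-chromen-2-one | COc1cc2oc(=O)cc(OC)c2c(C)c1-c1c(OC)cc(C)c(C(C)=O)c1O
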